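| flask | substrate | gas | remark | time |
|---|---|---|---|---|
| larch | 0.0030 M | 0.15 mM (held) | run made earlier |  |
| flask | 0.0020 M | 0.15 mM (held) |  | 50 min |

- larch (time / min: adduct / %, target / %): 2.00: 11.3, 7.0; 4.00: 4.6, 11.9; 6.00: 4.9, 14.2; 8.00: 1.7, 15.4; 10.0: 1.6, 16.5

(scatter of a reading: 1 percentage point)

1. the best time, 50 min at the latest, for adduct
2. the amount of adduct, in percent of the substrate charged, at that time

- what was read earlier has a scatter of 1 percentage point, one standard deviation
- at the start none of the gas is in solution

A curve fitted to the larch run has no rising limb to hold it: adduct is already falling from the first reading at 2.00 min. So I reckon by hand. In the larch run adduct plus target stays near 17.8% of the charge. I take that as the captured share and form the loss ratio, substrate lost per substrate captured (a selectivity factor). If loss is second order in substrate and capture first order, their rates stand in proportion to the substrate concentration, and that comparison drifts down as substrate falls. So, with the gas the same in both flasks, I scale the ratio with the charge.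

| Flask | Charge | Loss ratio | Captured share |
|---|---|---|---|
| larch | 0.0030 M | 4.61 | 17.8% |
| flask | 0.0020 M | 3.07 | 24.5% |

One number is not enough: it gives a sum, not a peak. Adduct's later fall in the larch run reads 0.244 /min. With the peak guessed at 1.00 min, I expect about 19.2%.

The forecast says 18% at 0.8 min, from a captured share of 22%, lower than mine: "The peak must come early".

The flask gives 20.4% at 0.778 min.

    substrate + coupling partner ⇌ adduct (K = 6000 /M, k = 210 /M/s)
    adduct → target (k = 0.00440 /s)
    gas ⇌ coupling partner, rate k3*(csat - [coupling partner]) (kL = 0.330 /s)
    2 substrate → self-condensation product (k = 9.30 /M/s)
    coupling partner → decomposed reagent (k = 0.00930 /s)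

The forecast holds within its tolerance, and my cheapest way near it took a ratio, a fall rate read from the larch run and a guessed time. At 50.0 min the flask holds 73.0% self-condensation product against 26.9% target, a ratio of 2.71 beside my 3.07.

With 8.0 × 10⁻⁴ M of substrate the loss ratio scales to 1.23, a captured share of 44.8%. That flask ends with 46.2% target, and its adduct peaks at 29.2%.

The numbers in the tables were computed for substances that don't exist, and the scatter is random.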